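**Remarks on the chemistry (assumptions)**
- Hydride is assumed to add to the C6 ketone of 9 from the convex face (the face of H4a and H7a), so that step 7 gives the (6R) alcohol 11.
- The (S,S) enantiomer of the ligand Taniaphos is assumed to give the (2R) product in step 3; if the sense of induction is the opposite, the (R,R) ligand is used.

## Analysis of the target

The target 28 is the diester of a tetrasubstituted cyclobutane-1,3-dicarboxylic acid with two bicyclic amino alcohols and has 14 stereocentres. The alcohols are 2,4,7-trimethyloctahydro-1H-cyclopenta[c]pyridin-6-ols (numbering C1, N2, C3, C4, C4a, C5, C6, C7, C7a).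

In the cyclobutane the two 4-hydroxy-3-methoxyphenyl groups (C2, C4) are cis to each other and to the C3 carboxyl, and trans to the C1 carboxyl. The ring has a local mirror plane through C1 and C3, so it carries no absolute configuration, but its two carboxyls are diastereotopic.

Each amino alcohol is a cis-fused piperidine–cyclopentane with H4a, H7a, the C4 methyl and the C7 methyl on one face (4R,4aR,7R,7aS). The two units differ only at C6. The C1 carboxyl carries the (6S) alcohol (oxygen on the convex face, cis to the C7 methyl). The C3 carboxyl carries the (6R) alcohol (oxygen on the concave face).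

Sensitive groups are two free phenols, two tertiary amines (N-oxidation), two hindered esters, and the ring carbon C3. C3 is cis to both neighbours and α to an ester, and can epimerise to the all-trans arrangement under base.

The difficulty is twofold. Five contiguous stereocentres per bicycle must be set in the absolute sense. Two C6-epimeric esters must also be placed on the right carboxyls of a symmetric core.

The strategy rests on the five-membered ring of the bicycle. C6 (oxygenated) sits between the methylene C5 and the methyl-bearing C7, and the ring is fused at C4a–C7a. At the ketone level this is a 2-methylcyclopentenone: C6 is a carbonyl carbon, C7 and C7a come from a methyl-substituted alkyne, and C5 and C4a from a terminal alkene. Both rings can therefore come from an acyclic nitrogen-tethered enyne whose only stereocentre is C4.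

## Retrosynthetic reasoning

**28 to 27.** The two phenol O–H bonds are masked as benzyl ethers. They survive every step of the assembly and are removed last by hydrogenolysis, which touches neither the esters nor the amines.

**27 to 26 and 11.** The ester at the C1 carboxyl is cut at its O–C6 bond. This ester is (6S), the opposite of alcohol 11, so a carboxylate displacement with inversion lets the same alcohol serve both esters. C1 is the unhindered carboxyl, and the nucleophile enters C6 from the open convex face. The acid is not activated, so the ring centres are safe.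

**26 to 25 to 23 and 11.** The ester at the C3 carboxyl is (6R), as in 11, so it is cut at the acyl–oxygen bond (acylation with retention). The C1 carboxyl is masked meanwhile as a tert-butyl ester, which is removed by acid. The forward order is fixed by the next disconnection: the amide must be cleaved with peroxide before any tertiary amine is present.

**23 to 21 to 20 to 16 and 18.** Both aryl–ring bonds are cut. An amide at C3 that directs palladium to the two cis methylene C–H bonds gives exactly the aryl/carboxyl/aryl cis,cis relationship. The trans ester at C1 is a bystander that comes in with 12. Amide 16 comes from acid 14 and amine 15, 14 from 12 by ester exchange (13), and 18 from phenol 17.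

**11 to 9 to 8 to 7.** The C6 hydroxyl and the N-methyl group come from a ketone and a methyl carbamate in one hydride reduction. The C7 methyl is placed on the convex face by equilibration of 8. The cis ring fusion comes from hydrogenation of the C7=C7a bond of enone 7.

**7 to 5.** The key disconnection cuts C4a–C7a, C5–C6 and C6–C7. It opens both rings to the acyclic enyne 5 plus one carbonyl carbon from the cobalt reagent. No other cut removes two rings and leaves a single stereocentre.

**5 to 4 to 2 and 3, 2 from 1.** The C4–CH3 bond is cut in the SN2′ sense, which leads to the achiral allylic bromide 4. Its N–C3 bond comes from alkylation of carbamate 2 with dibromide 3, and 2 from amine salt 1. The forward methylation must set C4 under catalyst control.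

## Alternatives that were turned down

**Alternative 1:** This alternative cuts the two aryl–cyclobutane bonds and makes the core the centre of the synthesis. Forward, Pd(OAc)2 (divalent palladium) with AgOAc couples two molecules of 18 with the two ring methylenes cis to a quinolin-8-yl amide. No ring is closed. The product is A1, the methyl ester analogue of 20.
- For: one operation fixes the relative configuration of all four ring carbons. The amide/ester pair differentiates the two carboxyls as the target needs. The reaction type is well established for cyclobutanecarboxamides.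
- Against: the core is achiral. Ten of the 14 stereocentres and all absolute configuration lie in the bicyclic amino alcohols, about which this step says nothing. The methyl ester of A1 is also not orthogonal to the basic peroxide cleavage of the amide.
- Comparison: on the core this alternative is as strong as anything available. The chosen route uses the same bond construction as a supporting operation (16 to 20, with a tert-butyl ester). What the chosen strategy offers in its place is a one-step construction of the bicycle, where the real difficulty lies.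

**Alternative 2:** This alternative cuts C4–C4a; an N-allyl group becomes C3, C4 and the C4 methyl. Forward, Fe(acac)3 (trivalent iron) and PhSiH3 transfer a hydrogen atom to the terminal alkene carbon. The secondary C4 radical adds 6-exo to the enone β-carbon C4a, and the α-keto radical is reduced and protonated. The product is A2.
- For: A2 already has the N-methyl group and the C6 ketone and is one hydride reduction from 11. That is shorter after the key step than the chosen route, and no nitrogen protecting group is needed. The cis fusion is enforced by the tether at C7a.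
- Against: only one bond and one ring are formed. The cyclopentenone substrate must already carry C7 and C7a as enantiopure, trans-disposed centres, both epimerisable (α and γ to the carbonyl). C4 arises from a planar radical, so only the chair-like transition state, not a catalyst, sets its methyl group. Reduction of the radical before the slower 6-exo closure is a likely competing process.
- Comparison: this alternative is stronger on late-stage step economy. The chosen route is stronger at the front: it forms three bonds and two rings from a chain made in three steps, and its only stereocentre is set by a catalyst.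

**Alternative 3:** This alternative cuts C7–C7a. Forward, Ph3PAuSbF6 (monovalent gold) activates the alkyne of a propargylic pivalate attached to a tetrahydropyridine. The pivaloyloxy group shifts 1,2, the pentadienyl cation cyclises, and hydrolysis gives enone A3. The propargylic configuration is transferred to C7a.
- For: the key step is catalytic in metal and needs neither stoichiometric cobalt nor CO. It is mild. The C4a=C5 bond of A3 can be hydrogenated to the cis fusion.
- Against: only the five-membered ring is closed. The piperidine ring with the C4 methyl must be built first, and an enantioenriched propargylic ester must be attached in the right relative configuration. That is two independent stereocentres in the substrate where the chosen route needs one. Chirality transfer holds only if cyclisation outruns ionisation to an achiral cation. In A3 both C4 and C7a are γ to the enone carbonyl and can be lost through the dienolate when C7 is equilibrated.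
- Comparison: this alternative is stronger on catalysis and atom economy in the key step. The chosen route is stronger on bonds formed per step, simplicity of the precursor, and robustness of the stereocentres.

Key step: step 4

## Route

**Fragment 1: amino alcohol 11 (steps 1–7)**

Step 1
Reactants: 1 but-2-yn-1-amine hydrochloride
Product: 2 methyl but-2-yn-1-ylcarbamate
Conditions: ClCO2Me (1.1 equiv), Et3N (2.2 equiv), CH2Cl2, 0 °C to rt
Reagents that add atoms: methyl chloroformate, COC(=O)Cl
Why: Carbamate formation from a primary amine and a chloroformate; the second equivalent of base frees the amine from its salt. The carbamate keeps nitrogen non-basic through the metal-mediated steps and later becomes the N-methyl group.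

Step 2
Reactants: 2 methyl but-2-yn-1-ylcarbamate; 3 (E)-1,4-dibromobut-2-ene
Product: 4 methyl [(2E)-4-bromobut-2-en-1-yl](but-2-yn-1-yl)carbamate
Conditions: NaH (1.1 equiv), 3 (4 equiv), DMF, 0 °C to rt
Reagents that add atoms: none
Why: SN2 N-alkylation of the sodium carbamate with a primary allylic bromide. The excess of the symmetric dibromide suppresses double substitution and is recovered.

Step 3
Reactants: 4 methyl [(2E)-4-bromobut-2-en-1-yl](but-2-yn-1-yl)carbamate
Product: 5 methyl (but-2-yn-1-yl)[(2R)-2-methylbut-3-en-1-yl]carbamate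
Conditions: MeMgBr (1.3 equiv), CuBr·SMe2 (3 mol %), (S,S)-Taniaphos (C43H39FeNP2, ferrocenyl diphosphine, 3.5 mol %), CH2Cl2, −75 °C
Reagents that add atoms: methylmagnesium bromide, C[Mg]Br
Why: Copper-catalysed enantioselective allylic alkylation (SN2′) of an (E)-allylic bromide that carries a protected nitrogen, with a Grignard reagent. The chiral complex of monovalent copper adds at the γ-carbon anti to bromide and reductive elimination is faster than allyl isomerisation, so the branched terminal alkene forms and the ligand selects the face that gives the (R) centre (the later C4). At −75 °C the carbamate and the alkyne are not attacked.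

Step 4
Reactants: 5 methyl (but-2-yn-1-yl)[(2R)-2-methylbut-3-en-1-yl]carbamate
Product: 7 methyl (4R,4aR)-4,7-dimethyl-6-oxo-1,3,4,4a,5,6-hexahydro-2H-cyclopenta[c]pyridine-2-carboxylate, via alkyne–Co2(CO)6 complex 6 (not isolated)
Conditions: Co2(CO)8 (1.1 equiv), CH2Cl2, rt; then N-methylmorpholine N-oxide (8 equiv), 0 °C to rt
Reagents that add atoms: dicobalt octacarbonyl Co2(CO)8 (one CO ligand, [C-]#[O+], becomes C6=O), [C-]#[O+].[C-]#[O+].[C-]#[O+].[C-]#[O+].[C-]#[O+].[C-]#[O+].[C-]#[O+].[C-]#[O+].[Co].[Co]
Why: Intramolecular Pauson–Khand reaction, the formal [2+2+1] union of alkyne, alkene and CO, of the kind known for nitrogen-tethered 1,7-enynes. Co2(CO)8 (zerovalent cobalt) first forms complex 6, and the amine oxide oxidises one CO ligand to CO2, which frees a coordination site for the alkene at low temperature. Insertion of the alkene into the Co–C7a bond forms C4a–C7a and closes the piperidine ring in the exo sense (C5 stays outside the six-membered ring); CO insertion and reductive elimination then form C5–C6 and C6–C7 and close the cyclopentenone. The tether fixes the regiochemistry: the alkyne carbon bearing CH2N must bond to the internal alkene carbon, so the methyl-bearing alkyne carbon becomes C7 next to the carbonyl. The only new stereocentre, C4a, is controlled by C4: in the chair-like arrangement of the forming six-membered ring the C4 methyl lies pseudo-equatorial, which puts H4a on the face of that methyl (4R,4aR). The step needs this 1,2-induction and needs ring closure to outrun decomposition of 6; the planar, non-coordinating carbamate nitrogen and the allylic methyl branch, which favours the folded conformer, are what should secure both. C4 itself is not touched, because no allylic C–H bond is broken.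

Step 5
Reactants: 7 methyl (4R,4aR)-4,7-dimethyl-6-oxo-1,3,4,4a,5,6-hexahydro-2H-cyclopenta[c]pyridine-2-carboxylate
Product: 8 methyl (4R,4aR,7S,7aS)-4,7-dimethyl-6-oxooctahydro-2H-cyclopenta[c]pyridine-2-carboxylate
Conditions: H2 (1 atm), 10% Pd/C, EtOAc, rt
Reagents that add atoms: none
Why: Heterogeneous syn hydrogenation of the tetrasubstituted enone. Hydrogen should add from the face of H4a, because the piperidine ring screens the other face; H7a therefore ends cis to H4a (cis fusion, 7aS) and the C7 methyl is left on the concave face for the moment.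

Step 6
Reactants: 8 methyl (4R,4aR,7S,7aS)-4,7-dimethyl-6-oxooctahydro-2H-cyclopenta[c]pyridine-2-carboxylate
Product: 9 methyl (4R,4aR,7R,7aS)-4,7-dimethyl-6-oxooctahydro-2H-cyclopenta[c]pyridine-2-carboxylate
Conditions: K2CO3, MeOH, rt
Reagents that add atoms: none
Why: Thermodynamic epimerisation through the C6 enolate. The C7 methyl leaves the concave face, where it is cis to C1 on the next carbon, for the convex face (7R); C4, C4a and C7a cannot enolise and C5 carries no stereocentre.

Step 7
Reactants: 9 methyl (4R,4aR,7R,7aS)-4,7-dimethyl-6-oxooctahydro-2H-cyclopenta[c]pyridine-2-carboxylate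
Product: 11 (4R,4aR,6R,7R,7aS)-2,4,7-trimethyloctahydro-1H-cyclopenta[c]pyridin-6-ol, via hydroxy carbamate 10 (not isolated)
Conditions: LiAlH4 (4 equiv), THF, −78 °C to 0 °C, then reflux
Reagents that add atoms: none
Why: Hydride reduction of the cyclopentanone, then on heating reduction of the methyl carbamate to the N-methyl amine. The small hydride should enter C6 from the convex face, which is also the approach that gives the alcohol trans to the neighbouring methyl group, as is usual for 2-methylcyclopentanones; the hydroxyl then lies on the concave face (6R).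

**Fragment 2: cyclobutane acid 23 (steps 8–14)**

Step 8
Reactants: 12 trans-3-(methoxycarbonyl)cyclobutane-1-carboxylic acid
Product: 13 1-tert-butyl 3-methyl trans-cyclobutane-1,3-dicarboxylate
Conditions: tert-butyl 2,2,2-trichloroacetimidate (2 equiv), BF3·OEt2 (5 mol %), CH2Cl2/cyclohexane, rt
Reagents that add atoms: tert-butyl 2,2,2-trichloroacetimidate, CC(C)(C)OC(=N)C(Cl)(Cl)Cl
Why: Acid-catalysed tert-butylation of a carboxylic acid with a trichloroacetimidate. No base is present, so the trans relationship of the ring substituents is kept.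

Step 9
Reactants: 13 1-tert-butyl 3-methyl trans-cyclobutane-1,3-dicarboxylate
Product: 14 trans-3-(tert-butoxycarbonyl)cyclobutane-1-carboxylic acid
Conditions: LiOH·H2O (1.1 equiv), THF/H2O 3:1, 0 °C; then dilute HCl to pH 3
Reagents that add atoms: lithium hydroxide (hydroxide oxygen), [Li+].[OH-]
Why: Selective saponification of the methyl ester beside the hindered tert-butyl ester. Hydrolysis at 0 °C is much faster than enolisation, so the trans configuration should be retained.

Step 10
Reactants: 14 trans-3-(tert-butoxycarbonyl)cyclobutane-1-carboxylic acid; 15 quinolin-8-amine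
Product: 16 tert-butyl trans-3-(quinolin-8-ylcarbamoyl)cyclobutane-1-carboxylate
Conditions: EDC·HCl (1.3 equiv), DMAP (0.3 equiv), CH2Cl2, rt
Reagents that add atoms: none
Why: Carbodiimide amide coupling. It installs the N,N-bidentate amide that directs the C–H arylation.

Step 11
Reactants: 17 4-iodo-2-methoxyphenol
Product: 18 1-(benzyloxy)-4-iodo-2-methoxybenzene
Conditions: BnBr (1.1 equiv), K2CO3 (1.5 equiv), DMF, rt
Reagents that add atoms: benzyl bromide, BrCc1ccccc1
Why: Williamson ether synthesis on the phenol. The benzyl ether survives all later steps and is removed last.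

Step 12
Reactants: 16 tert-butyl trans-3-(quinolin-8-ylcarbamoyl)cyclobutane-1-carboxylate; 18 1-(benzyloxy)-4-iodo-2-methoxybenzene (two molecules are incorporated)
Product: 20 tert-butyl (1α,2β,3β,4β)-2,4-bis[4-(benzyloxy)-3-methoxyphenyl]-3-(quinolin-8-ylcarbamoyl)cyclobutane-1-carboxylate, via monoaryl amide 19 (not isolated)
Conditions: Pd(OAc)2 (10 mol %), AgOAc (3 equiv), 18 (4 equiv), toluene, 110 °C
Reagents that add atoms: none
Why: Aminoquinoline-directed β-C(sp3)–H arylation, known for cyclobutanecarboxamides including twofold arylation. Divalent palladium, held by the amide and quinoline nitrogens, cleaves the methylene C–H bond cis to the amide in a five-membered palladacycle; oxidative addition of the aryl iodide (tetravalent palladium) and reductive elimination form the aryl–ring bond while AgOAc takes up iodide. Both methylenes react in turn, so both aryl groups end cis to the C3 amide and trans to the C1 ester, and C1 and C3 are not touched.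

Step 13
Reactants: 20 tert-butyl (1α,2β,3β,4β)-2,4-bis[4-(benzyloxy)-3-methoxyphenyl]-3-(quinolin-8-ylcarbamoyl)cyclobutane-1-carboxylate
Product: 21 tert-butyl (1α,2β,3β,4β)-2,4-bis[4-(benzyloxy)-3-methoxyphenyl]-3-[(tert-butoxycarbonyl)(quinolin-8-yl)carbamoyl]cyclobutane-1-carboxylate
Conditions: Boc2O (3 equiv), DMAP (1 equiv), MeCN, 50 °C
Reagents that add atoms: di-tert-butyl dicarbonate, CC(C)(C)OC(=O)OC(=O)OC(C)(C)C
Why: N-acylation of the secondary amide gives a twisted N-acyl carbamate. Its ring acyl C–N bond is thereby activated for cleavage under mild conditions.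

Step 14
Reactants: 21 tert-butyl (1α,2β,3β,4β)-2,4-bis[4-(benzyloxy)-3-methoxyphenyl]-3-[(tert-butoxycarbonyl)(quinolin-8-yl)carbamoyl]cyclobutane-1-carboxylate
Product: 23 1-tert-butyl hydrogen (1α,2β,3β,4β)-2,4-bis[4-(benzyloxy)-3-methoxyphenyl]cyclobutane-1,3-dicarboxylate (free acid at C3, cis to both aryl groups), via peroxy acid 22 (not isolated)
Conditions: LiOH·H2O (2 equiv), 30% aq. H2O2 (6 equiv), THF/H2O 3:1, 0 °C; then aq. Na2SO3; then dilute HCl to pH 4
Reagents that add atoms: hydrogen peroxide (as lithium hydroperoxide), OO
Why: Hydroperoxide is a small, weakly basic α-effect nucleophile and should attack the activated ring acyl carbonyl in preference to the carbamate carbonyl and the tert-butyl ester; sulfite reduces the peroxy acid. The low basicity at 0 °C should leave the all-cis C3 centre intact, and no amine is yet present that peroxide could oxidise.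

**Union and end game (steps 15–18)**

Step 15
Reactants: 23 1-tert-butyl hydrogen (1α,2β,3β,4β)-2,4-bis[4-(benzyloxy)-3-methoxyphenyl]cyclobutane-1,3-dicarboxylate; 11 (4R,4aR,6R,7R,7aS)-2,4,7-trimethyloctahydro-1H-cyclopenta[c]pyridin-6-ol
Product: 25 1-tert-butyl 3-[(4R,4aR,6R,7R,7aS)-2,4,7-trimethyloctahydro-1H-cyclopenta[c]pyridin-6-yl] (1α,2β,3β,4β)-2,4-bis[4-(benzyloxy)-3-methoxyphenyl]cyclobutane-1,3-dicarboxylate, via acid chloride 24 (not isolated)
Conditions: 1-chloro-N,N,2-trimethylprop-1-en-1-amine (1.2 equiv), CH2Cl2, 0 °C to rt; then 11 (1.2 equiv), pyridine (3 equiv), DMAP (0.2 equiv), CH2Cl2, 0 °C to rt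
Reagents that add atoms: none
Why: The acyl chloride is formed under neutral conditions, so the tert-butyl ester and the benzyl ethers see no HCl; DMAP-catalysed acylation of the secondary alcohol follows. The C6–O bond is not broken, so the (6R) configuration is kept. A ketene from 24 would need an exocyclic double bond on the four-membered ring, which disfavours loss of the C3 configuration.

Step 16
Reactants: 25 1-tert-butyl 3-[(4R,4aR,6R,7R,7aS)-2,4,7-trimethyloctahydro-1H-cyclopenta[c]pyridin-6-yl] (1α,2β,3β,4β)-2,4-bis[4-(benzyloxy)-3-methoxyphenyl]cyclobutane-1,3-dicarboxylate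
Product: 26 3-[(4R,4aR,6R,7R,7aS)-2,4,7-trimethyloctahydro-1H-cyclopenta[c]pyridin-6-yl] hydrogen (1α,2β,3β,4β)-2,4-bis[4-(benzyloxy)-3-methoxyphenyl]cyclobutane-1,3-dicarboxylate (free acid at C1)
Conditions: TFA/CH2Cl2 1:4, Et3SiH (3 equiv), 0 °C to rt; then pH 7 buffer
Reagents that add atoms: none
Why: Acidolysis of the tert-butyl ester by alkyl–oxygen cleavage; the silane reduces the tert-butyl cation before it can alkylate the electron-rich aryl rings. The secondary alkyl ester, the benzyl ethers and the protonated amine are stable, and no base is present that could epimerise C3.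

Step 17
Reactants: 26 3-[(4R,4aR,6R,7R,7aS)-2,4,7-trimethyloctahydro-1H-cyclopenta[c]pyridin-6-yl] hydrogen (1α,2β,3β,4β)-2,4-bis[4-(benzyloxy)-3-methoxyphenyl]cyclobutane-1,3-dicarboxylate; 11 (4R,4aR,6R,7R,7aS)-2,4,7-trimethyloctahydro-1H-cyclopenta[c]pyridin-6-ol
Product: 27 1-[(4R,4aR,6S,7R,7aS)-2,4,7-trimethyloctahydro-1H-cyclopenta[c]pyridin-6-yl] 3-[(4R,4aR,6R,7R,7aS)-2,4,7-trimethyloctahydro-1H-cyclopenta[c]pyridin-6-yl] (1α,2β,3β,4β)-2,4-bis[4-(benzyloxy)-3-methoxyphenyl]cyclobutane-1,3-dicarboxylate
Conditions: PPh3 (2.5 equiv), DIAD (2.5 equiv), 11 (1.5 equiv), THF, 0 °C to rt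
Reagents that add atoms: none
Why: Mitsunobu esterification. The alcohol is activated as its alkoxyphosphonium ion and displaced by the unhindered C1 carboxylate from the open convex face in an SN2 reaction, with inversion at C6 (6R to 6S). The acid is not activated, so the ring centres cannot epimerise.

Step 18
Reactants: 27 1-[(4R,4aR,6S,7R,7aS)-2,4,7-trimethyloctahydro-1H-cyclopenta[c]pyridin-6-yl] 3-[(4R,4aR,6R,7R,7aS)-2,4,7-trimethyloctahydro-1H-cyclopenta[c]pyridin-6-yl] (1α,2β,3β,4β)-2,4-bis[4-(benzyloxy)-3-methoxyphenyl]cyclobutane-1,3-dicarboxylate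
Product: 28 1-[(4R,4aR,6S,7R,7aS)-2,4,7-trimethyloctahydro-1H-cyclopenta[c]pyridin-6-yl] 3-[(4R,4aR,6R,7R,7aS)-2,4,7-trimethyloctahydro-1H-cyclopenta[c]pyridin-6-yl] (1α,2β,3β,4β)-2,4-bis(4-hydroxy-3-methoxyphenyl)cyclobutane-1,3-dicarboxylate (CNP0283097.4)
Conditions: H2 (1 atm), 10% Pd/C, MeOH/EtOAc 1:1, rt
Reagents that add atoms: none
Why: Hydrogenolysis of the two aryl benzyl ethers. Esters, tertiary amines and the cyclobutane are inert under these conditions and no stereocentre is involved.

## Compound list

1 | but-2-yn-1-amine hydrochloride | CC#CCN.Cl | starting material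
2 | methyl but-2-yn-1-ylcarbamate | CC#CCNC(=O)OC | intermediate
3 | (E)-1,4-dibromobut-2-ene | BrC/C=C/CBr | starting material
4 | methyl [(2E)-4-bromobut-2-en-1-yl](but-2-yn-1-yl)carbamate | CC#CCN(C(=O)OC)C/C=C/CBr | intermediate
5 | methyl (but-2-yn-1-yl)[(2R)-2-methylbut-3-en-1-yl]carbamate | CC#CCN(C(=O)OC)C[C@H](C)C=C | intermediate
6 | μ-alkyne hexacarbonyldicobalt complex of 5 (Co2(CO)6 on the C7≡C7a alkyne) | CC12C3(CN(C(=O)OC)C[C@H](C)C=C)[Co]1(=C=O)(=C=O)(=C=O)[Co]23(=C=O)(=C=O)=C=O | intermediate
7 | methyl (4R,4aR)-4,7-dimethyl-6-oxo-1,3,4,4a,5,6-hexahydro-2H-cyclopenta[c]pyridine-2-carboxylate | O=C1C[C@H]2C(CN(C(=O)OC)C[C@@H]2C)=C1C | intermediate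
8 | methyl (4R,4aR,7S,7aS)-4,7-dimethyl-6-oxooctahydro-2H-cyclopenta[c]pyridine-2-carboxylate | O=C1C[C@H]2[C@H](CN(C(=O)OC)C[C@@H]2C)[C@@H]1C | intermediate
9 | methyl (4R,4aR,7R,7aS)-4,7-dimethyl-6-oxooctahydro-2H-cyclopenta[c]pyridine-2-carboxylate | O=C1C[C@H]2[C@H](CN(C(=O)OC)C[C@@H]2C)[C@H]1C | intermediate
10 | methyl (4R,4aR,6R,7R,7aS)-6-hydroxy-4,7-dimethyloctahydro-2H-cyclopenta[c]pyridine-2-carboxylate | O[C@@H]1C[C@H]2[C@H](CN(C(=O)OC)C[C@@H]2C)[C@H]1C | intermediate
11 | (4R,4aR,6R,7R,7aS)-2,4,7-trimethyloctahydro-1H-cyclopenta[c]pyridin-6-ol | O[C@@H]1C[C@H]2[C@H](CN(C)C[C@@H]2C)[C@H]1C | intermediate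
12 | trans-3-(methoxycarbonyl)cyclobutane-1-carboxylic acid | COC(=O)[C@H]1C[C@H](C(=O)O)C1 | starting material
13 | 1-tert-butyl 3-methyl trans-cyclobutane-1,3-dicarboxylate | COC(=O)[C@H]1C[C@H](C(=O)OC(C)(C)C)C1 | intermediate
14 | trans-3-(tert-butoxycarbonyl)cyclobutane-1-carboxylic acid | CC(C)(C)OC(=O)[C@H]1C[C@H](C(=O)O)C1 | intermediate
15 | quinolin-8-amine | Nc1cccc2cccnc12 | starting material
16 | tert-butyl trans-3-(quinolin-8-ylcarbamoyl)cyclobutane-1-carboxylate | CC(C)(C)OC(=O)[C@H]1C[C@H](C(=O)Nc2cccc3cccnc23)C1 | intermediate
17 | 4-iodo-2-methoxyphenol | COc1cc(I)ccc1O | starting material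
18 | 1-(benzyloxy)-4-iodo-2-methoxybenzene | COc1cc(I)ccc1OCc1ccccc1 | intermediate
19 | tert-butyl (1α,2β,3β)-2-[4-(benzyloxy)-3-methoxyphenyl]-3-(quinolin-8-ylcarbamoyl)cyclobutane-1-carboxylate (racemic; one enantiomer drawn) | COc1cc([C@@H]2[C@@H](C(=O)OC(C)(C)C)C[C@@H]2C(=O)Nc2cccc3cccnc23)ccc1OCc1ccccc1 | intermediate
20 | tert-butyl (1α,2β,3β,4β)-2,4-bis[4-(benzyloxy)-3-methoxyphenyl]-3-(quinolin-8-ylcarbamoyl)cyclobutane-1-carboxylate | COc1cc([C@@H]2[C@@H](C(=O)OC(C)(C)C)[C@H](c3ccc(OCc4ccccc4)c(OC)c3)[C@@H]2C(=O)Nc2cccc3cccnc23)ccc1OCc1ccccc1 | intermediate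
21 | tert-butyl (1α,2β,3β,4β)-2,4-bis[4-(benzyloxy)-3-methoxyphenyl]-3-[(tert-butoxycarbonyl)(quinolin-8-yl)carbamoyl]cyclobutane-1-carboxylate | COc1cc([C@@H]2[C@@H](C(=O)OC(C)(C)C)[C@H](c3ccc(OCc4ccccc4)c(OC)c3)[C@@H]2C(=O)N(C(=O)OC(C)(C)C)c2cccc3cccnc23)ccc1OCc1ccccc1 | intermediate
22 | (1α,2β,3β,4β)-2,4-bis[4-(benzyloxy)-3-methoxyphenyl]-1-(tert-butoxycarbonyl)cyclobutane-3-carboperoxoic acid | COc1cc([C@@H]2[C@@H](C(=O)OC(C)(C)C)[C@H](c3ccc(OCc4ccccc4)c(OC)c3)[C@@H]2C(=O)OO)ccc1OCc1ccccc1 | intermediate
23 | 1-tert-butyl hydrogen (1α,2β,3β,4β)-2,4-bis[4-(benzyloxy)-3-methoxyphenyl]cyclobutane-1,3-dicarboxylate (acid at C3) | COc1cc([C@@H]2[C@@H](C(=O)OC(C)(C)C)[C@H](c3ccc(OCc4ccccc4)c(OC)c3)[C@@H]2C(=O)O)ccc1OCc1ccccc1 | intermediate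
24 | tert-butyl (1α,2β,3β,4β)-2,4-bis[4-(benzyloxy)-3-methoxyphenyl]-3-(chlorocarbonyl)cyclobutane-1-carboxylate | COc1cc([C@@H]2[C@@H](C(=O)OC(C)(C)C)[C@H](c3ccc(OCc4ccccc4)c(OC)c3)[C@@H]2C(=O)Cl)ccc1OCc1ccccc1 | intermediate
25 | 1-tert-butyl 3-[(4R,4aR,6R,7R,7aS)-2,4,7-trimethyloctahydro-1H-cyclopenta[c]pyridin-6-yl] (1α,2β,3β,4β)-2,4-bis[4-(benzyloxy)-3-methoxyphenyl]cyclobutane-1,3-dicarboxylate | COc1cc([C@@H]2[C@@H](C(=O)OC(C)(C)C)[C@H](c3ccc(OCc4ccccc4)c(OC)c3)[C@@H]2C(=O)O[C@@H]2C[C@H]3[C@H](CN(C)C[C@@H]3C)[C@H]2C)ccc1OCc1ccccc1 | intermediate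
26 | 3-[(4R,4aR,6R,7R,7aS)-2,4,7-trimethyloctahydro-1H-cyclopenta[c]pyridin-6-yl] hydrogen (1α,2β,3β,4β)-2,4-bis[4-(benzyloxy)-3-methoxyphenyl]cyclobutane-1,3-dicarboxylate (acid at C1) | COc1cc([C@@H]2[C@@H](C(=O)O)[C@H](c3ccc(OCc4ccccc4)c(OC)c3)[C@@H]2C(=O)O[C@@H]2C[C@H]3[C@H](CN(C)C[C@@H]3C)[C@H]2C)ccc1OCc1ccccc1 | intermediate
27 | 1-[(4R,4aR,6S,7R,7aS)-2,4,7-trimethyloctahydro-1H-cyclopenta[c]pyridin-6-yl] 3-[(4R,4aR,6R,7R,7aS)-2,4,7-trimethyloctahydro-1H-cyclopenta[c]pyridin-6-yl] (1α,2β,3β,4β)-2,4-bis[4-(benzyloxy)-3-methoxyphenyl]cyclobutane-1,3-dicarboxylate | COc1cc([C@@H]2[C@@H](C(=O)O[C@H]3C[C@H]4[C@H](CN(C)C[C@@H]4C)[C@H]3C)[C@H](c3ccc(OCc4ccccc4)c(OC)c3)[C@@H]2C(=O)O[C@@H]2C[C@H]3[C@H](CN(C)C[C@@H]3C)[C@H]2C)ccc1OCc1ccccc1 | intermediate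
28 | 1-[(4R,4aR,6S,7R,7aS)-2,4,7-trimethyloctahydro-1H-cyclopenta[c]pyridin-6-yl] 3-[(4R,4aR,6R,7R,7aS)-2,4,7-trimethyloctahydro-1H-cyclopenta[c]pyridin-6-yl] (1α,2β,3β,4β)-2,4-bis(4-hydroxy-3-methoxyphenyl)cyclobutane-1,3-dicarboxylate | COc1cc([C@@H]2[C@@H](C(=O)O[C@H]3C[C@H]4[C@H](CN(C)C[C@@H]4C)[C@H]3C)[C@H](c3ccc(O)c(OC)c3)[C@@H]2C(=O)O[C@@H]2C[C@H]3[C@H](CN(C)C[C@@H]3C)[C@H]2C)ccc1O | target

## Step count and least certain steps

Total: 18 steps. Longest linear sequence: 11 steps (steps 1–7, then 15–18). The core branch is 10 steps (steps 8–10, 12–14, then 15–18); step 11 is a one-step side branch.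

**Step 4 (key step).** Alkene insertion may be slow, because a six-membered ring has to form from a 1,7-enyne. Complex 6 could then decompose before it cyclises. The small C4 methyl may also control C4a only partly.

The fallback sets out from 5 and comes back at 11. It replaces the cobalt reaction by a reversible zirconocene cyclisation on a basic amine tether, in which the methyl group can settle equatorial under thermodynamic control.
- LiAlH4 reduces the carbamate of 5 to (2R)-N-(but-2-yn-1-yl)-N,2-dimethylbut-3-en-1-amine F1.
- Cp2ZrCl2 (tetravalent zirconium) with two equivalents of n-BuLi gives a divalent zirconocene equivalent, which forms the bis(cyclopentadienyl)zirconacyclopentene F2 (zirconium bonded to C5 and C7).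
- CO (1 atm) converts it into (4R,4aR)-2,4,7-trimethyl-1,2,3,4,4a,5-hexahydro-6H-cyclopenta[c]pyridin-6-one F3.
- Hydrogenation as in step 5 gives (4R,4aR,7S,7aS)-2,4,7-trimethyloctahydro-6H-cyclopenta[c]pyridin-6-one F4.
- Epimerisation as in step 6 gives (4R,4aR,7R,7aS)-2,4,7-trimethyloctahydro-6H-cyclopenta[c]pyridin-6-one F5, the same compound as A2.
- Hydride reduction of the ketone then gives 11.

**Step 7.** Facial selectivity of hydride addition may be poor. The convex face carries the C7 methyl and the concave face is screened by the piperidine ring, so the two steric effects oppose each other.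

The fallback sets out from 9 and comes back at 27. The C6 epimer formed alongside 11, (4R,4aR,6S,7R,7aS)-2,4,7-trimethyloctahydro-1H-cyclopenta[c]pyridin-6-ol F6, is separated and not discarded. It already has the configuration of the C1 ester. It is joined to acid 26 by carbodiimide acylation (EDC·HCl, DMAP), which goes with retention and gives 27. Alcohol 11 is then needed only for step 15.

**Step 15.** Acylation may be incomplete, because the carboxyl is flanked by two cis aryl groups and the hydroxyl sits on the concave face. Under forcing conditions the C3 configuration may be lost through enolisation of the activated acyl group, driven by relief of the all-cis strain.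

The fallback sets out from 21 and 11 and comes back at 25. Alcohol 11 is deprotonated with n-BuLi at −78 °C to lithium (4R,4aR,6R,7R,7aS)-2,4,7-trimethyloctahydro-1H-cyclopenta[c]pyridin-6-olate F7. The alkoxide attacks the twisted N-acyl carbamate 21 directly, the known alcoholysis of Boc-activated amides. This skips the free acid and the acid chloride.

**Step 14.** Hydroperoxide may attack the carbamate carbonyl of the Boc group in place of the crowded ring acyl carbonyl, which would return amide 20. Base-induced epimerisation at C3 is the second risk.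

The fallback sets out from 14 and 18 and comes back at 23. It uses no auxiliary. The free carboxylic acid of 14 directs the twofold β-C–H arylation itself (Pd(OAc)2, an N-acetyl amino acid ligand, Ag2CO3, K2HPO4, (CF3)2CHOH, 100 °C), a known reaction type for free aliphatic acids. It makes no new compound.

**Step 3.** Enantioselectivity or SN2′ selectivity may be eroded, because the carbamate carbonyl and the alkyne are additional donors for copper and magnesium.

The fallback sets out from 11 of insufficient enantiomeric purity and comes back at 11. It replaces catalyst control by classical resolution. The amine is crystallised as its 1:1 salt F8, using the enantiomer of threo-2,3-bis(benzoyloxy)butanedioic acid that gives the less soluble salt with 11, and is set free with aqueous NaOH.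

## Further compounds

F1 | step 4 | (2R)-N-(but-2-yn-1-yl)-N,2-dimethylbut-3-en-1-amine | CC#CCN(C)C[C@H](C)C=C
F2 | step 4 | (4R,4aR)-6,6-bis(cyclopentadienyl)-2,4,7-trimethyl-1,2,3,4,4a,5-hexahydro-6-zirconacyclopenta[c]pyridine (zirconacyclopentene) | C1=CC(C=C1)[Zr]1(C2C=CC=C2)C[C@H]2C(CN(C)C[C@@H]2C)=C1C
F3 | step 4 | (4R,4aR)-2,4,7-trimethyl-1,2,3,4,4a,5-hexahydro-6H-cyclopenta[c]pyridin-6-one | O=C1C[C@H]2C(CN(C)C[C@@H]2C)=C1C
F4 | step 4 | (4R,4aR,7S,7aS)-2,4,7-trimethyloctahydro-6H-cyclopenta[c]pyridin-6-one | O=C1C[C@H]2[C@H](CN(C)C[C@@H]2C)[C@@H]1C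
F5 | step 4 | (4R,4aR,7R,7aS)-2,4,7-trimethyloctahydro-6H-cyclopenta[c]pyridin-6-one (same compound as A2) | O=C1C[C@H]2[C@H](CN(C)C[C@@H]2C)[C@H]1C
F6 | step 7 | (4R,4aR,6S,7R,7aS)-2,4,7-trimethyloctahydro-1H-cyclopenta[c]pyridin-6-ol | O[C@H]1C[C@H]2[C@H](CN(C)C[C@@H]2C)[C@H]1C
F7 | step 15 | lithium (4R,4aR,6R,7R,7aS)-2,4,7-trimethyloctahydro-1H-cyclopenta[c]pyridin-6-olate | [Li+].[O-][C@@H]1C[C@H]2[C@H](CN(C)C[C@@H]2C)[C@H]1C
F0 | step 14 | none | none
F8 | step 3 | 1:1 salt of 11 with threo-2,3-bis(benzoyloxy)butanedioic acid (one enantiomer; configuration of the acid not encoded in the SMILES) | O[C@@H]1C[C@H]2[C@H](CN(C)C[C@@H]2C)[C@H]1C.OC(=O)C(OC(=O)c1ccccc1)C(OC(=O)c1ccccc1)C(O)=O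
A1 | alternative 1 | methyl (1α,2β,3β,4β)-2,4-bis[4-(benzyloxy)-3-methoxyphenyl]-3-(quinolin-8-ylcarbamoyl)cyclobutane-1-carboxylate | COc1cc([C@@H]2[C@@H](C(=O)OC)[C@H](c3ccc(OCc4ccccc4)c(OC)c3)[C@@H]2C(=O)Nc2cccc3cccnc23)ccc1OCc1ccccc1
A2 | alternative 2 | (4R,4aR,7R,7aS)-2,4,7-trimethyloctahydro-6H-cyclopenta[c]pyridin-6-one | O=C1C[C@H]2[C@H](CN(C)C[C@@H]2C)[C@H]1C
A3 | alternative 3 | methyl (4R,7R,7aR)-4,7-dimethyl-6-oxo-1,3,4,6,7,7a-hexahydro-2H-cyclopenta[c]pyridine-2-carboxylate | O=C1C=C2[C@H](CN(C(=O)OC)C[C@@H]2C)[C@H]1C
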